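## Retrosynthetic overview
1. The target comes from the tertiary alcohol by O-acetylation in the last step, which does not touch the C9–O bond (fatty-acid numbering, C1 = CO2H).
2. The cyclopentenone is made by forming C9–C13 through conrotatory 4π closure of a 2-hydroxypentadienyl cation. This is the ring closure of the octadecanoid pathway (allene oxide to 12-oxophytodienoic acid), run here on a cation that already carries the C9 oxygen.
3. That cation comes from a 2,5-disubstituted furylcarbinol and water (oxa-Piancatelli manifold). A chiral counter-anion selects the sense of rotation and so sets C9. C13 is then equilibrated, as in the natural cis-to-trans drift of these cyclopentenones.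
4. The furylcarbinol, which holds all 18 carbons, comes from furan, (Z)-hex-3-enal and 8-bromooctanoic acid in one pot. The aldehyde comes from leaf alcohol.
5. There is only one ring, and it is formed in step 3.

In step 3, whichever of the two equally available catalyst enantiomers delivers the (1S) carbinol centre is used.

## Route

Step 1
Reactants: 1 (Z)-hex-3-en-1-ol
Product: 2 (Z)-hex-3-enal
Conditions: IBX (2-iodoxybenzoic acid, 1.2 equiv), DMSO, 23 °C, 2 h; pentane extraction, dried, used at once
Reagents that add atoms: none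
Why: Hypervalent-iodine alcohol oxidation runs under neutral, non-enolising conditions, so the skipped (Z)-alkene neither moves into conjugation nor isomerises, and no stereocentre is formed.

Step 2
Reactants: 2 (Z)-hex-3-enal; 3 furan; 4 8-bromooctanoic acid
Product: 9 8-{5-[(1RS,3Z)-1-hydroxyhex-3-en-1-yl]furan-2-yl}octanoic acid, via 2-furyllithium 5 (not isolated), via lithium furylhexenolate 6 (not isolated), via C5-lithiated alkoxide 7 (not isolated), via lithium 8-bromooctanoate 8 (not isolated)
Conditions: 3, n-BuLi (1.0 equiv), THF, −78 → 0 °C; 2, −78 °C, 30 min; n-BuLi (1.1 equiv), TMEDA, −78 → 0 °C, 2 h; 8 (from 4 + n-BuLi 1.0 equiv, THF, −78 °C), DMPU, −40 → 23 °C, 12 h; cold 0.5 M HCl to pH 4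
Reagents that add atoms: none
Why: This is a sequential α-lithiation, 1,2-addition, α'-lithiation and SN2 alkylation of furan, in which 5 adds to 2 at −78 °C faster than it enolises it, the second n-BuLi removes the remaining α-H of 6, and the C–Li of 7 (more nucleophilic than its alkoxide and unreactive toward a lithium carboxylate at or below 23 °C) displaces the primary bromide of 8; the carbinol centre forms racemic, which does not matter because step 3 erases it.

Step 3
Reactants: 9 8-{5-[(1RS,3Z)-1-hydroxyhex-3-en-1-yl]furan-2-yl}octanoic acid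
Product: 12 8-{(1S,5S)-1-hydroxy-4-oxo-5-[(2Z)-pent-2-en-1-yl]cyclopent-2-en-1-yl}octanoic acid, via 1,4-dihydroxypentadienyl cation 10 (not isolated), via (1S,5R)-epimer 11 (not isolated)
Conditions: 3,3'-bis(2,4,6-triisopropylphenyl)-1,1'-binaphthyl-2,2'-diyl N-triflylphosphoramide (C51H57F3NO5PS, 10 mol %, enantiomer chosen for the 1S configuration of 12), H2O (20 equiv), toluene/1,4-dioxane 4:1, 40 °C, 24 h; then Na2SO4, DBU (1.6 equiv), 0 → 23 °C, 2 h; cold aq. citric acid; chromatography (residual 11 re-equilibrated)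
Reagents that add atoms: water, O
Why: Proposed new method: a catalytic enantioselective oxa-Piancatelli rearrangement in which the strong chiral acid ionises the carbinol (the substrate's own CO2H is too weak to run a background reaction at 40 °C), water adds at the alkyl-bearing furan carbon and ring opening gives 10, the C9-hydroxylated analogue of the allene-oxide-derived 2-oxidopentadienyl cation, whose two O–H groups hydrogen-bond to the confined chiral phosphoramidate so that only one sense of the allowed conrotatory 4π closure is open (this sets C9 = ring C1 as S), the out,out geometry (the oxygen donor rotates outward) puts OH and pentenyl trans in 11, and DBU then inverts only the enolisable C13 (ring C5) to the more stable trans-dialkyl isomer 12 (5S, about 5:1 expected by analogy with the cis-to-trans epimerisation of 12-oxophytodienoic acid); the closest known reaction types are the racemic ZnCl2-mediated Piancatelli rearrangement of 5-alkyl-2-furyl homoallyl carbinols, the chiral-phosphoric-acid aza-Piancatelli rearrangement and the chiral N-triflylphosphoramide Nazarov cyclisation.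

Step 4
Reactants: 12 8-{(1S,5S)-1-hydroxy-4-oxo-5-[(2Z)-pent-2-en-1-yl]cyclopent-2-en-1-yl}octanoic acid
Product: 14 8-{(1S,5S)-1-acetoxy-4-oxo-5-[(2Z)-pent-2-en-1-yl]cyclopent-2-en-1-yl}octanoic acid, via acetic mixed anhydride 13 (not isolated)
Conditions: Ac2O (6 equiv), DMAP (0.2 equiv), pyridine/CH2Cl2, 0 → 23 °C, 16 h; then H2O/THF, 23 °C, 1 h
Reagents that add atoms: acetic anhydride, CC(=O)OC(C)=O; water, O
Why: DMAP-catalysed (Steglich-type) acylation acetylates the tertiary alcohol on oxygen, so C1 keeps its configuration (ionisation would need a destabilised 4-oxocyclopentenyl cation), pyridine and DMAP are too weak to cause E1cB loss of acetate, C5 is already the thermodynamic epimer, and the CO2H is only transiently tied up as 13, which the water quench hydrolyses.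

## Compound list
1 | (Z)-hex-3-en-1-ol | CC/C=C\CCO | starting material
2 | (Z)-hex-3-enal | CC/C=C\CC=O | intermediate
3 | furan | c1ccoc1 | starting material
4 | 8-bromooctanoic acid | OC(=O)CCCCCCCBr | starting material
5 | 2-furyllithium | [Li]c1ccco1 | intermediate
6 | lithium (Z)-1-(furan-2-yl)hex-3-en-1-olate (racemic) | CC/C=C\CC(O[Li])c1ccco1 | intermediate
7 | lithium (Z)-1-(5-lithiofuran-2-yl)hex-3-en-1-olate (racemic) | CC/C=C\CC(O[Li])c1ccc([Li])o1 | intermediate
8 | lithium 8-bromooctanoate | [Li+].[O-]C(=O)CCCCCCCBr | intermediate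
9 | 8-{5-[(1RS,3Z)-1-hydroxyhex-3-en-1-yl]furan-2-yl}octanoic acid (racemic carbinol) | CC/C=C\CC(O)c1ccc(CCCCCCCC(=O)O)o1 | intermediate
10 | (10Z,12Z,15Z)-9,12-dihydroxypentadienyl cation (O-protonated 12-hydroxy-9-oxooctadeca-10,12,15-trienoic acid), ion pair with the chiral phosphoramidate | CC/C=C\C/C=C(O)/C=C\C(=[OH+])CCCCCCCC(=O)O | intermediate
11 | 8-{(1S,5R)-1-hydroxy-4-oxo-5-[(2Z)-pent-2-en-1-yl]cyclopent-2-en-1-yl}octanoic acid (OH trans to pentenyl, chains cis) | CC/C=C\C[C@H]1C(=O)C=C[C@]1(CCCCCCCC(=O)O)O | intermediate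
12 | 8-{(1S,5S)-1-hydroxy-4-oxo-5-[(2Z)-pent-2-en-1-yl]cyclopent-2-en-1-yl}octanoic acid (OH cis to pentenyl, chains trans) | CC/C=C\C[C@@H]1C(=O)C=C[C@]1(CCCCCCCC(=O)O)O | intermediate
13 | acetic 8-{(1S,5S)-1-acetoxy-4-oxo-5-[(2Z)-pent-2-en-1-yl]cyclopent-2-en-1-yl}octanoic anhydride | CC/C=C\C[C@@H]1C(=O)C=C[C@]1(CCCCCCCC(=O)OC(C)=O)OC(C)=O | intermediate
14 | 8-{(1S,5S)-1-acetoxy-4-oxo-5-[(2Z)-pent-2-en-1-yl]cyclopent-2-en-1-yl}octanoic acid (CNP0348716.1) | CC/C=C\C[C@@H]1C(=O)C=C[C@]1(CCCCCCCC(=O)O)OC(C)=O | target

## Step count and risks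
- Total steps: 4.
- Longest linear sequence: 4 (1 → 2 → 9 → 12 → 14).

**Most likely to fail: step 3.**
- Risks:
  - The enantioselective oxa variant is unproven.
  - The carbinol may dehydrate to a dienylfuran.
  - Neutral 10 may tautomerise to the ene-dione.
  - DBU may cause retro-aldol erosion of ee or drift to the 4-hydroxy-2,3-dialkyl isomer.
- Fallback: it sets out from 9 and comes back at 12, and it obtains absolute configuration by resolution instead of catalyst control.
  - The established racemic rearrangement (ZnCl2, aqueous 1,4-dioxane, reflux) gives 11 together with its mirror image, the (1R,5S)-hydroxy acid F1.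
  - DBU equilibration as above gives 12 together with its mirror image, the (1R,5R)-hydroxy acid F2.
  - Preparative supercritical-fluid chromatography on a polysaccharide chiral phase separates 12 from F2.
  - F2 can be racemised by base-induced retro-aldol/aldol and recycled.

**Second: step 2.**
- Risks:
  - 5 may enolise 2.
  - Alkylation of 7 by the bromo-carboxylate may be sluggish.
- Fallback: it sets out from 2 and comes back at 9, and it replaces the SN2 alkylation by cross-coupling.
  - 2,5-Dibromofuran undergoes a single Br/Li exchange (n-BuLi, Et2O, −78 °C) to 5-bromo-2-furyllithium F3.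
  - F3 adds to 2 to give (Z)-1-(5-bromofuran-2-yl)hex-3-en-1-ol F4.
  - Ethyl 8-bromooctanoate with Zn dust and LiCl in THF gives (8-ethoxy-8-oxooctyl)zinc bromide F5.
  - Negishi coupling of F4 with F5 (Pd(OAc)2, SPhos, THF, 23 °C) gives ethyl 8-{5-[(1RS,3Z)-1-hydroxyhex-3-en-1-yl]furan-2-yl}octanoate F6.
  - LiOH in THF/H2O converts F6 into 9.

**Third: step 4.**
- Risks:
  - The tertiary alcohol is hindered.
  - The β-acetoxy ketone may lose acetate by E1cB on contact with base.
  - The mixed anhydride complicates the reaction.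
- Fallback: it sets out from 12 and comes back at 14. It masks the acid and keeps the acetate away from all base.
  - tert-Butyl 2,2,2-trichloroacetimidate (CH2Cl2/cyclohexane, 23 °C) gives the tert-butyl ester of 12 F7.
  - Lewis-acid-catalysed acetylation (Ac2O, Sc(OTf)3 5 mol %, MeCN, −20 °C) gives the tert-butyl ester of 14 F8.
  - TFA/CH2Cl2 at 0 °C releases 14.

## Further compounds
F1 | step 3 | 8-{(1R,5S)-1-hydroxy-4-oxo-5-[(2Z)-pent-2-en-1-yl]cyclopent-2-en-1-yl}octanoic acid | CC/C=C\C[C@@H]1C(=O)C=C[C@@]1(CCCCCCCC(=O)O)O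
F2 | step 3 | 8-{(1R,5R)-1-hydroxy-4-oxo-5-[(2Z)-pent-2-en-1-yl]cyclopent-2-en-1-yl}octanoic acid | CC/C=C\C[C@H]1C(=O)C=C[C@@]1(CCCCCCCC(=O)O)O
F3 | step 2 | 5-bromo-2-furyllithium | [Li]c1ccc(Br)o1
F4 | step 2 | (Z)-1-(5-bromofuran-2-yl)hex-3-en-1-ol (racemic) | CC/C=C\CC(O)c1ccc(Br)o1
F5 | step 2 | (8-ethoxy-8-oxooctyl)zinc bromide | CCOC(=O)CCCCCCC[Zn]Br
F6 | step 2 | ethyl 8-{5-[(1RS,3Z)-1-hydroxyhex-3-en-1-yl]furan-2-yl}octanoate | CC/C=C\CC(O)c1ccc(CCCCCCCC(=O)OCC)o1
F7 | step 4 | tert-butyl 8-{(1S,5S)-1-hydroxy-4-oxo-5-[(2Z)-pent-2-en-1-yl]cyclopent-2-en-1-yl}octanoate | CC/C=C\C[C@@H]1C(=O)C=C[C@]1(CCCCCCCC(=O)OC(C)(C)C)O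
F8 | step 4 | tert-butyl 8-{(1S,5S)-1-acetoxy-4-oxo-5-[(2Z)-pent-2-en-1-yl]cyclopent-2-en-1-yl}octanoate | CC/C=C\C[C@@H]1C(=O)C=C[C@]1(CCCCCCCC(=O)OC(C)(C)C)OC(C)=O
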